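**Plan** (lignan numbering: oxolane ring O–C9–C8–C8'–C9'; carbinol C7 on C8, carbinol C7' on C8')
- Retrosynthesis: cut C7'–aryl (aryl Grignard + aldehyde), then the ring bond between the O-bound CH2 C9' and the ring CH C8', then the O–C9' ether bond (stannylmethylation), last C7–C8 (aldol).
- Forward: a crotonate aldol joins silylated vanillin to the C9–C8–C8'–C7' chain; reduction and O-alkylation place a tin-bearing CH2 on O9; the oxolane then closes by C9'–C8' bond formation; C7' is oxidised to the aldehyde and arylated.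
- Enabling feature: C9' is a CH2 bound only to the ring oxygen and C8', so it can be carried as an α-alkoxy carbanion. C8' bears the one-carbon branch C7', which can be the end of a vinyl group; O–C9–C8–C8'=C7' is then a homoallyl ether set up for 5-exo ring closure.
- Stereochemistry: C7 and C8 from the (S)-benzyloxazolidinone auxiliary (syn aldol); C8' from C8 in the cyclization (trans); C7' from C8' in the Felkin–Anh/chelate-controlled Grignard addition.
- Protection: phenols as triisopropylsilyl ethers, C7–OH as a tert-butyldimethylsilyl ether, all removed by fluoride in the last step.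

Key step: step 7

Remark: Ar = 3-methoxy-4-(triisopropylsilyloxy)phenyl in all names below.

Step 1
Reactants: 1 vanillin (4-hydroxy-3-methoxybenzaldehyde)
Product: 2 3-methoxy-4-(triisopropylsilyloxy)benzaldehyde
Conditions: TIPSCl, imidazole, DMF, rt
Reagents that add atoms: triisopropylsilyl chloride CC(C)[Si](Cl)(C(C)C)C(C)C
Why: Imidazole-promoted O-silylation of the phenol (silyl ether formation) gives a bulky aryl silyl ether that should survive alkyllithium, hydride and alkaline peroxide and fall to fluoride at the end.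

Step 2
Reactants: 3 (S)-4-benzyl-1,3-oxazolidin-2-one; 4 (E)-but-2-enoyl chloride
Product: 6 (S)-4-benzyl-3-[(E)-but-2-enoyl]-1,3-oxazolidin-2-one, via lithium oxazolidinide 5 (not isolated)
Conditions: n-BuLi, THF, −78 °C; then 4, −78 to 0 °C
Reagents that add atoms: none
Why: N-Acylation of the lithiated oxazolidinone by the acid chloride should give the crotonate imide without touching the stereocentre of the auxiliary.

Step 3
Reactants: 6 (S)-4-benzyl-3-[(E)-but-2-enoyl]-1,3-oxazolidin-2-one; 2 3-methoxy-4-(triisopropylsilyloxy)benzaldehyde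
Product: 8 (S)-4-benzyl-3-[(2S,3S)-3-Ar-2-ethenyl-3-hydroxypropanoyl]-1,3-oxazolidin-2-one, via dibutylboron dienolate 7 (not isolated)
Conditions: Bu2BOTf, Et3N, CH2Cl2, −78 to 0 °C; 2, −78 to 0 °C; then pH 7 buffer, MeOH, H2O2, 0 °C
Reagents that add atoms: none
Why: Evans boron aldol reaction of a crotonate imide: γ-deprotonation gives the (Z)-dienolate, which should react at its α-carbon through a Zimmerman–Traxler chair on the face away from the benzyl group, setting C7 and C8 as the syn (2S,3S) adduct with the C8'=C7' vinyl group already in place.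

Step 4
Reactants: 8 (S)-4-benzyl-3-[(2S,3S)-3-Ar-2-ethenyl-3-hydroxypropanoyl]-1,3-oxazolidin-2-one
Product: 9 (1S,2R)-1-Ar-2-ethenylpropane-1,3-diol
Conditions: LiBH4, MeOH (1 equiv), THF, 0 °C
Reagents that add atoms: none
Why: Hydride reduction of the imide carbonyl should release the primary C9 alcohol and the auxiliary while leaving both stereocentres and the isolated vinyl group untouched.

Step 5
Reactants: 9 (1S,2R)-1-Ar-2-ethenylpropane-1,3-diol; 10 tributyl(iodomethyl)stannane
Product: 12 (1S,2R)-1-Ar-2-{[(tributylstannyl)methoxy]methyl}but-3-en-1-ol, via sodium alkoxide 11 (not isolated)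
Conditions: NaH (1 equiv), THF, 0 °C; then 10, DMF, 0 °C to rt
Reagents that add atoms: none
Why: Williamson etherification with one equivalent of base should alkylate the unhindered primary alkoxide much faster than the hindered benzylic hydroxyl, installing the future C9' as a tin-bearing carbon on O9.

Step 6
Reactants: 12 (1S,2R)-1-Ar-2-{[(tributylstannyl)methoxy]methyl}but-3-en-1-ol
Product: 13 tert-butyl({(1S,2R)-1-Ar-2-{[(tributylstannyl)methoxy]methyl}but-3-en-1-yl}oxy)dimethylsilane
Conditions: TBSOTf, 2,6-lutidine, CH2Cl2, −78 °C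
Reagents that add atoms: tert-butyldimethylsilyl triflate CC(C)(C)[Si](C)(C)OS(=O)(=O)C(F)(F)F
Why: Silylation of the remaining benzylic alcohol with a silyl triflate and a hindered pyridine base should mask the only acidic proton before the organolithium step.

Step 7
Reactants: 13 tert-butyl({(1S,2R)-1-Ar-2-{[(tributylstannyl)methoxy]methyl}but-3-en-1-yl}oxy)dimethylsilane
Product: 17 [(3S,4R)-4-{(S)-Ar[(tert-butyldimethylsilyl)oxy]methyl}oxolan-3-yl]methanol, via α-alkoxymethyllithium 14 (not isolated), via cyclized alkyllithium 15 (not isolated), via dimethyl boronate 16 (not isolated)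
Conditions: n-BuLi, THF, −78 °C then 0 °C; B(OMe)3, −78 °C to rt; H2O2, aq NaOH, 0 °C
Reagents that add atoms: hydrogen peroxide OO
Why: Tin–lithium exchange converts the O-bound CH2SnBu3 group into an α-alkoxymethyllithium, so that C9', normally an acceptor carbon, reacts with reversed polarity and adds across the unactivated C8'=C7' vinyl group by intramolecular carbolithiation; the primary alkyllithium formed at C7' is then borylated and oxidised with retention to the hydroxymethyl group. The closest known reaction type is the anionic cyclization of (tributylstannyl)methyl homoallyl ethers to 3-(lithiomethyl)oxolanes, a heteroatom variant of the 5-hexenyllithium cyclization. The oxolane ring closes in the 5-exo-trig mode through a chair-like transition state with lithium coordinated to the alkene. The new stereocentre C8' is controlled by the existing centre C8, whose bulky silyloxybenzyl group sits pseudo-equatorial at the allylic position and so should end up trans to the lithiomethyl group. The step needs exchange and 5-exo addition to be faster than Wittig rearrangement, proton transfer or attack at silicon; this is secured by the homoallylic (not allylic) ether, which rules out a [2,3] shift and makes the [1,2] shift of a primary alkyl group slow, by the terminal unhindered alkene and by silylation of the only hydroxyl group.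

Step 8
Reactants: 17 [(3S,4R)-4-{(S)-Ar[(tert-butyldimethylsilyl)oxy]methyl}oxolan-3-yl]methanol
Product: 18 (3R,4R)-4-{(S)-Ar[(tert-butyldimethylsilyl)oxy]methyl}oxolane-3-carbaldehyde
Conditions: Dess–Martin periodinane, CH2Cl2, 0 °C to rt
Reagents that add atoms: none
Why: Dess–Martin oxidation of the primary alcohol should stop at the aldehyde under non-basic conditions, keeping the trans C8/C8' relationship, which is also the thermodynamically preferred one at this epimerisable centre.

Step 9
Reactants: 19 4-bromo-2-methoxyphenol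
Product: 20 (4-bromo-2-methoxyphenoxy)triisopropylsilane
Conditions: TIPSCl, imidazole, DMF, rt
Reagents that add atoms: triisopropylsilyl chloride CC(C)[Si](Cl)(C(C)C)C(C)C
Why: Silyl ether formation as in step 1 should prepare the aryl bromide for metalation.

Step 10
Reactants: 18 (3R,4R)-4-{(S)-Ar[(tert-butyldimethylsilyl)oxy]methyl}oxolane-3-carbaldehyde; 20 (4-bromo-2-methoxyphenoxy)triisopropylsilane
Product: 22 (R)-[(3R,4R)-4-{(S)-Ar[(tert-butyldimethylsilyl)oxy]methyl}oxolan-3-yl](Ar)methanol, via arylmagnesium bromide 21 (not isolated)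
Conditions: 20, Mg, THF, rt; then 18, THF/CH2Cl2, −78 °C; aq NH4Cl
Reagents that add atoms: none
Why: Grignard addition to the aldehyde: Felkin–Anh attack anti to the larger ring branch C8, reinforced by magnesium chelation between the carbonyl oxygen and the ring oxygen, should deliver the aryl group to the face that gives the (R)-carbinol at C7'.

Step 11
Reactants: 22 (R)-[(3R,4R)-4-{(S)-Ar[(tert-butyldimethylsilyl)oxy]methyl}oxolan-3-yl](Ar)methanol
Product: 23 (S)-[(3R,4R)-4-[(R)-hydroxy(4-hydroxy-3-methoxyphenyl)methyl]oxolan-3-yl](4-hydroxy-3-methoxyphenyl)methanol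
Conditions: Bu4NF, AcOH, THF, 0 °C to rt
Reagents that add atoms: none
Why: Fluoride-mediated desilylation should remove the two aryl silyl ethers and the benzylic silyl ether in one operation, with acetic acid buffering the phenoxides so that the p-hydroxybenzylic alcohols do not eliminate to quinone methides.

**Compound list**
1 | vanillin | COc1cc(C=O)ccc1O | starting material
2 | 3-methoxy-4-(triisopropylsilyloxy)benzaldehyde | COc1cc(C=O)ccc1O[Si](C(C)C)(C(C)C)C(C)C | intermediate
3 | (S)-4-benzyl-1,3-oxazolidin-2-one | O=C1N[C@@H](Cc2ccccc2)CO1 | starting material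
4 | (E)-but-2-enoyl chloride | C/C=C/C(=O)Cl | starting material
5 | lithium salt of 3 (lithium oxazolidinide) | [Li]N1[C@@H](Cc2ccccc2)COC1=O | intermediate
6 | (S)-4-benzyl-3-[(E)-but-2-enoyl]-1,3-oxazolidin-2-one | C/C=C/C(=O)N1[C@@H](Cc2ccccc2)COC1=O | intermediate
7 | dibutylboron (Z)-dienolate of 6 | C=C/C=C(\OB(CCCC)CCCC)N1[C@@H](Cc2ccccc2)COC1=O | intermediate
8 | (S)-4-benzyl-3-[(2S,3S)-3-Ar-2-ethenyl-3-hydroxypropanoyl]-1,3-oxazolidin-2-one | COc1cc([C@@H](O)[C@H](C=C)C(=O)N2[C@@H](Cc3ccccc3)COC2=O)ccc1O[Si](C(C)C)(C(C)C)C(C)C | intermediate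
9 | (1S,2R)-1-Ar-2-ethenylpropane-1,3-diol | COc1cc([C@@H](O)[C@H](C=C)CO)ccc1O[Si](C(C)C)(C(C)C)C(C)C | intermediate
10 | tributyl(iodomethyl)stannane | CCCC[Sn](CCCC)(CCCC)CI | starting material
11 | sodium primary alkoxide of 9 | COc1cc([C@@H](O)[C@H](C=C)CO[Na])ccc1O[Si](C(C)C)(C(C)C)C(C)C | intermediate
12 | (1S,2R)-1-Ar-2-{[(tributylstannyl)methoxy]methyl}but-3-en-1-ol | COc1cc([C@@H](O)[C@H](C=C)COC[Sn](CCCC)(CCCC)CCCC)ccc1O[Si](C(C)C)(C(C)C)C(C)C | intermediate
13 | tert-butyl({(1S,2R)-1-Ar-2-{[(tributylstannyl)methoxy]methyl}but-3-en-1-yl}oxy)dimethylsilane | COc1cc([C@@H](O[Si](C)(C)C(C)(C)C)[C@H](C=C)COC[Sn](CCCC)(CCCC)CCCC)ccc1O[Si](C(C)C)(C(C)C)C(C)C | intermediate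
14 | α-alkoxymethyllithium from 13 (Li in place of SnBu3) | COc1cc([C@@H](O[Si](C)(C)C(C)(C)C)[C@H](C=C)COC[Li])ccc1O[Si](C(C)C)(C(C)C)C(C)C | intermediate
15 | {(3R,4R)-4-{(S)-Ar[(tert-butyldimethylsilyl)oxy]methyl}oxolan-3-yl}methyllithium (trans) | COc1cc([C@@H](O[Si](C)(C)C(C)(C)C)[C@H]2COC[C@@H]2C[Li])ccc1O[Si](C(C)C)(C(C)C)C(C)C | intermediate
16 | dimethyl {(3R,4R)-4-{(S)-Ar[(tert-butyldimethylsilyl)oxy]methyl}oxolan-3-yl}methylboronate | COc1cc([C@@H](O[Si](C)(C)C(C)(C)C)[C@H]2COC[C@@H]2CB(OC)OC)ccc1O[Si](C(C)C)(C(C)C)C(C)C | intermediate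
17 | [(3S,4R)-4-{(S)-Ar[(tert-butyldimethylsilyl)oxy]methyl}oxolan-3-yl]methanol | COc1cc([C@@H](O[Si](C)(C)C(C)(C)C)[C@H]2COC[C@@H]2CO)ccc1O[Si](C(C)C)(C(C)C)C(C)C | intermediate
18 | (3R,4R)-4-{(S)-Ar[(tert-butyldimethylsilyl)oxy]methyl}oxolane-3-carbaldehyde | COc1cc([C@@H](O[Si](C)(C)C(C)(C)C)[C@H]2COC[C@@H]2C=O)ccc1O[Si](C(C)C)(C(C)C)C(C)C | intermediate
19 | 4-bromo-2-methoxyphenol | COc1cc(Br)ccc1O | starting material
20 | (4-bromo-2-methoxyphenoxy)triisopropylsilane | COc1cc(Br)ccc1O[Si](C(C)C)(C(C)C)C(C)C | intermediate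
21 | [3-methoxy-4-(triisopropylsilyloxy)phenyl]magnesium bromide | COc1cc([Mg]Br)ccc1O[Si](C(C)C)(C(C)C)C(C)C | intermediate
22 | (R)-[(3R,4R)-4-{(S)-Ar[(tert-butyldimethylsilyl)oxy]methyl}oxolan-3-yl](Ar)methanol | COc1cc([C@@H](O[Si](C)(C)C(C)(C)C)[C@H]2COC[C@@H]2[C@@H](O)c2ccc(O[Si](C(C)C)(C(C)C)C(C)C)c(OC)c2)ccc1O[Si](C(C)C)(C(C)C)C(C)C | intermediate
23 | (S)-[(3R,4R)-4-[(R)-hydroxy(4-hydroxy-3-methoxyphenyl)methyl]oxolan-3-yl](4-hydroxy-3-methoxyphenyl)methanol | COc1cc([C@@H](O)[C@H]2COC[C@@H]2[C@@H](O)c2ccc(O)c(OC)c2)ccc1O | target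

**Step count**
Total steps: 11. Longest linear sequence: 9 steps (steps 2 to 8, then 10 and 11, starting from 3).

**Steps most likely to fail, with fallbacks**

Risk 1, step 7. The α-alkoxymethyllithium may be protonated or may abstract the benzylic proton before it cyclizes, or the cyclized alkyllithium may attack the neighbouring silyl ether before it is trapped. The fallback forms the same C9'–C8' bond by cationic chemistry; it sets out from diol 9 and returns at aldehyde 18. Diol 9 would be converted with MOMCl and iPr2NEt into the primary methoxymethyl ether F1, and the benzylic hydroxyl silylated (TBSOTf, 2,6-lutidine) to give the silyl ether F2. Cross-metathesis of the vinyl group with allyltrimethylsilane (second-generation Grubbs catalyst) should give the allylsilane F3. With SnCl4 in CH2Cl2 at −78 °C the methoxymethyl ether ionises to the O9-bound methylene oxocarbenium ion, which the allylsilane captures at C8' (intramolecular Hosomi–Sakurai reaction) to give the trans 4-ethenyloxolane F4. Oxidative cleavage of the vinyl group (OsO4 catalytic, NaIO4, 2,6-lutidine) then gives aldehyde 18; any cis isomer should equilibrate to trans at this stage with a mild base.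

Risk 2, step 10. Facial selectivity in the aryl addition to the α-branched aldehyde may be poor. The fallback sets out from 18 and returns at 22. The Grignard addition would be run without regard to selectivity, and the mixture of 22 and its C7' epimer F5 oxidised with Dess–Martin periodinane to the aryl ketone F6. Reduction of F6 with BH3·SMe2 and 2-methyl-CBS-oxazaborolidine (enantiomer chosen for the drawn C7' configuration; Corey–Bakshi–Shibata reduction, aryl as the large group) should then set the (R)-carbinol by reagent control and give 22.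

Risk 3, step 5. Alkylation may occur at the benzylic hydroxyl or at both hydroxyls. The fallback sets out from 9 and returns at 12. Diol 9 would be heated with Bu2SnO in toluene with removal of water to give the six-membered dibutylstannylene acetal F7. Treatment of F7 with 10 and CsF in DMF should alkylate the tin-activated primary oxygen selectively and give 12 after aqueous work-up.

Further compounds
F1 | step 7 | (1S,2R)-1-Ar-2-[(methoxymethoxy)methyl]but-3-en-1-ol | COc1cc([C@@H](O)[C@H](C=C)COCOC)ccc1O[Si](C(C)C)(C(C)C)C(C)C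
F2 | step 7 | tert-butyl({(1S,2R)-1-Ar-2-[(methoxymethoxy)methyl]but-3-en-1-yl}oxy)dimethylsilane | COc1cc([C@@H](O[Si](C)(C)C(C)(C)C)[C@H](C=C)COCOC)ccc1O[Si](C(C)C)(C(C)C)C(C)C
F3 | step 7 | tert-butyl({(1S,2R,3E)-1-Ar-2-[(methoxymethoxy)methyl]-5-(trimethylsilyl)pent-3-en-1-yl}oxy)dimethylsilane | COc1cc([C@@H](O[Si](C)(C)C(C)(C)C)[C@H](/C=C/C[Si](C)(C)C)COCOC)ccc1O[Si](C(C)C)(C(C)C)C(C)C
F4 | step 7 | tert-butyl{(S)-[(3R,4R)-4-ethenyloxolan-3-yl](Ar)methoxy}dimethylsilane | COc1cc([C@@H](O[Si](C)(C)C(C)(C)C)[C@H]2COC[C@@H]2C=C)ccc1O[Si](C(C)C)(C(C)C)C(C)C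
F5 | step 10 | (S)-[(3R,4R)-4-{(S)-Ar[(tert-butyldimethylsilyl)oxy]methyl}oxolan-3-yl](Ar)methanol | COc1cc([C@@H](O[Si](C)(C)C(C)(C)C)[C@H]2COC[C@@H]2[C@H](O)c2ccc(O[Si](C(C)C)(C(C)C)C(C)C)c(OC)c2)ccc1O[Si](C(C)C)(C(C)C)C(C)C
F6 | step 10 | [(3R,4R)-4-{(S)-Ar[(tert-butyldimethylsilyl)oxy]methyl}oxolan-3-yl](Ar)methanone | COc1cc([C@@H](O[Si](C)(C)C(C)(C)C)[C@H]2COC[C@@H]2C(=O)c2ccc(O[Si](C(C)C)(C(C)C)C(C)C)c(OC)c2)ccc1O[Si](C(C)C)(C(C)C)C(C)C
F7 | step 5 | (4S,5R)-4-Ar-2,2-dibutyl-5-ethenyl-1,3,2-dioxastanninane | COc1cc([C@@H](O[Sn](CCCC)(CCCC)O2)[C@H](C=C)C2)ccc1O[Si](C(C)C)(C(C)C)C(C)C
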